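Benzofuran numbering: ring A = C3a, C4, C5, C6, C7, C7a; ring B = O1, C2, C3, C3a, C7a.
Retrosynthetic cuts, in order: both C5–prenyl bonds (ring A becomes aromatic again), the C7–acyl bond, the two C–CH3 bonds of the carbinol (back to a C2 ester), then O1–C2 and C2–C3 together.
Enabling feature: in ring B the single carbon C2 is bonded to both O1 and the C3 methylene. Ring B therefore divides into a four-atom ortho-quinone methide (O1=C7a–C3a=C3H2) and a one-carbon ylide (C2).
Forward order: ring A is bought as a phloroglucinol aldehyde and ring B closes in the [4+1] annulation. Then follow ester to CMe2OH, C7 acylation through the bromide, hydrogenolysis, and last the dearomatising double prenylation at C5.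
Stereochemistry: C2 (S) is the only stereocentre. It is set in the annulation by a cinchona-derived ammonium leaving group on the ylide and becomes non-epimerisable one step later.
Benzyl ethers mask O4 and O6 because neutral hydrogenolysis removes them without harming the tertiary alcohol and before any alkene is present; C7 is acylated without acid for the same reason.

Key step: step 6

Assumption: the cinchona ylide that furnishes (S) at C2 is the one used; the sense of induction on a CH2-terminated methide has no direct analogy, and both pseudo-enantiomeric salts are available by the same two steps.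

Step 1
Reactants: 1 2,4,6-trihydroxybenzaldehyde; 2 benzyl bromide
Product: 4 2,4-bis(benzyloxy)-6-hydroxybenzaldehyde, via 4-O-benzyl ether 3 (not isolated)
Conditions: BnBr (2.05 equiv), K2CO3 (2.1 equiv), DMF, 0 °C to rt
Reagents that add atoms: benzyl bromide (2), BrCc1ccccc1
Why: Williamson ether synthesis under stoichiometric control: the para hydroxyl, most acidic and not hydrogen-bonded, reacts first (3), one ortho hydroxyl follows, and the last is held back by its hydrogen bond to the aldehyde oxygen.

Step 2
Reactants: 4 2,4-bis(benzyloxy)-6-hydroxybenzaldehyde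
Product: 5 3,5-bis(benzyloxy)-2-(hydroxymethyl)phenol
Conditions: NaBH4, THF–MeOH, 0 °C; pH 7 work-up, used without chromatography
Reagents that add atoms: none
Why: Borohydride reduction of an aldehyde; low temperature, short contact and a neutral work-up should keep the electron-rich salicyl alcohol from ionising, being reduced further or self-condensing.

Step 3
Reactants: 5 3,5-bis(benzyloxy)-2-(hydroxymethyl)phenol; 6 sodium p-toluenesulfinate
Product: 7 3,5-bis(benzyloxy)-2-(tosylmethyl)phenol
Conditions: TolSO2Na (2 equiv), AcOH–H2O–THF, rt
Reagents that add atoms: sodium p-toluenesulfinate (6), Cc1ccc(cc1)S(=O)[O-].[Na+]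
Why: Acid-promoted SN1 benzylic substitution: the alcohol, activated by an ortho hydroxyl and by ortho and para benzyloxy groups, should ionise already in acetic acid, and the soft sulfur of the excess sulfinate captures the cation faster than a second arene can, giving a storable sulfone.

Step 4
Reactants: 8 quinine or quinidine; 9 iodomethane
Product: 10 9-O-methylquinine or 9-O-methylquinidine
Conditions: NaH, DMF, 0 °C to rt; MeI (1.05 equiv), 0 °C
Reagents that add atoms: iodomethane (9), CI
Why: Williamson ether synthesis on the preformed C9 sodium alkoxide, which is far more nucleophilic toward one equivalent of MeI at 0 °C than the quinuclidine nitrogen, with C8 and C9 untouched.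

Step 5
Reactants: 10 9-O-methylquinine or 9-O-methylquinidine; 11 methyl bromoacetate
Product: 12 1-(2-methoxy-2-oxoethyl)-9-O-methylquininium or -quinidinium bromide (quaternised at the quinuclidine nitrogen)
Conditions: BrCH2CO2Me (1.05 equiv), THF, rt; salt filtered off
Reagents that add atoms: methyl bromoacetate (11), COC(=O)CBr
Why: Menshutkin quaternisation, selective for the sp3 quinuclidine nitrogen over the much less nucleophilic quinoline nitrogen, with precipitation of the salt preventing a second alkylation.

Step 6
Reactants: 7 3,5-bis(benzyloxy)-2-(tosylmethyl)phenol; 12 1-(2-methoxy-2-oxoethyl)-9-O-methylquininium or -quinidinium bromide, whichever delivers (S)-16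
Product: 16 methyl (S)-4,6-bis(benzyloxy)-2,3-dihydrobenzofuran-2-carboxylate, via ortho-quinone methide 13 (not isolated), via ammonium ylide 14 (not isolated), via betaine 15 (not isolated)
Conditions: 12 (1.3 equiv), Cs2CO3 (3 equiv), CH2Cl2, 0 °C
Reagents that add atoms: none
Why: Proposed new method: Cs2CO3 deprotonates phenol 7, which expels p-toluenesulfinate (E1cB) to give ortho-quinone methide 13, and it deprotonates salt 12 to the ester-stabilised ylide 14, whose carbon adds to the exocyclic CH2 of 13 (C2–C3 bond, ring A rearomatises) to give betaine 15. The phenoxide oxygen of 15 then displaces the quinuclidine nitrogen at C2 with inversion (O1–C2 bond), a 5-exo-tet SN2 closure of ring B that returns amine 10 for recovery. The closest known reaction types are the enantioselective [4+1] annulation of cinchona-derived ammonium ylides with in situ generated, aryl-substituted ortho-quinone methides and the racemic [4+1] annulation of CH2-terminated methides with sulfonium or pyridinium ylides; new here is that the chiral ammonium group alone must set a single stereocentre on a methide without a substituent at its terminus. C2 is controlled by the cinchona-derived ammonium group: the quinoline and C9 methoxy substituents shield one face of the planar ylide in the addition, and since the C2–H of 15 lies between N+ and the ester the two betaine epimers can equilibrate, so that with the appropriate alkaloid the (R)-epimer, expected to reach the anti-periplanar O···C2–N+ alignment with less strain, should drain into (S)-16. The step needs chemoselective capture of 13 by 14 instead of methide self-condensation, which is secured by the slow heterogeneous release of 13, the reversibility of sulfinate return, the damping of the methide by its two benzyloxy donors and the excess of 12; regioselectivity is trivial because only one oxygen flanks the CH2 and no alkene or second acidic site is present. Low temperature, a carbonate base and immediate use of 16 in step 7 guard the new α-aryloxy ester centre against epimerisation.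

Step 7
Reactants: 16 methyl (S)-4,6-bis(benzyloxy)-2,3-dihydrobenzofuran-2-carboxylate; 17 methylmagnesium bromide
Product: 19 (S)-2-[4,6-bis(benzyloxy)-2,3-dihydrobenzofuran-2-yl]propan-2-ol, via methyl ketone 18 (not isolated)
Conditions: MeMgBr (3.5 equiv), THF, −78 to 0 °C (ester added to the reagent)
Reagents that add atoms: methylmagnesium bromide (17), C[Mg]Br
Why: Double Grignard addition to an ester through ketone 18; with the ester added to excess reagent at low temperature, carbonyl addition, helped by chelation to O1, should outrun enolisation, so C2 keeps its configuration and is no longer epimerisable in 19.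

Step 8
Reactants: 19 (S)-2-[4,6-bis(benzyloxy)-2,3-dihydrobenzofuran-2-yl]propan-2-ol; 20 N-bromosuccinimide
Product: 21 (S)-2-[4,6-bis(benzyloxy)-7-bromo-2,3-dihydrobenzofuran-2-yl]propan-2-ol
Conditions: NBS (1.0 equiv), CH2Cl2, −78 to 0 °C, dark
Reagents that add atoms: N-bromosuccinimide (20), O=C1CCC(=O)N1Br
Why: Electrophilic aromatic bromination: C7 is flanked by the tied-back ring oxygen O1 and one benzyloxy group whereas C5 lies between two freely rotating benzyloxy groups, the same bias that sends NBS to C8 of 5,7-dialkoxychromans and flavans, and the tertiary alcohol is inert under these non-acidic conditions.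

Step 9
Reactants: 21 (S)-2-[4,6-bis(benzyloxy)-7-bromo-2,3-dihydrobenzofuran-2-yl]propan-2-ol; 22 N-methoxy-N-methylisobutyramide
Product: 25 1-[(2S)-4,6-bis(benzyloxy)-2-(2-hydroxypropan-2-yl)-2,3-dihydrobenzofuran-7-yl]-2-methylpropan-1-one, via aryllithium alkoxide 23 (not isolated), via tetrahedral adduct 24 (not isolated)
Conditions: n-BuLi (2.2 equiv), THF, −78 °C; then 22 (2 equiv), −78 to 0 °C
Reagents that add atoms: N-methoxy-N-methylisobutyramide (22), CC(C)C(=O)N(C)OC
Why: Bromine–lithium exchange followed by Weinreb ketone synthesis: the first equivalent of n-BuLi makes the alkoxide, the second gives aryllithium 23 faster than benzylic deprotonation at −78 °C, and the chelated adduct 24 releases the ketone only on work-up, so there is no over-addition and no acid ever meets the tertiary alcohol.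

Step 10
Reactants: 25 1-[(2S)-4,6-bis(benzyloxy)-2-(2-hydroxypropan-2-yl)-2,3-dihydrobenzofuran-7-yl]-2-methylpropan-1-one
Product: 26 1-[(2S)-4,6-dihydroxy-2-(2-hydroxypropan-2-yl)-2,3-dihydrobenzofuran-7-yl]-2-methylpropan-1-one
Conditions: H2 (1 atm), Pd/C, EtOAc–MeOH, rt
Reagents that add atoms: none
Why: Catalytic hydrogenolysis of aryl benzyl ethers under neutral conditions; the hindered conjugated ketone, the homobenzylic O1–C2 bond and the tertiary alcohol should not be reduced, and no alkene is present yet.

Step 11
Reactants: 26 1-[(2S)-4,6-dihydroxy-2-(2-hydroxypropan-2-yl)-2,3-dihydrobenzofuran-7-yl]-2-methylpropan-1-one; 27 prenyl bromide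
Product: 29 garcinielliptone HD, via 5-prenyl phenol 28 (not isolated)
Conditions: prenyl bromide (2.5 equiv, in portions), KOH (3 equiv), H2O–MeOH, 0 °C to rt; 1 M HCl work-up
Reagents that add atoms: prenyl bromide (27), CC(C)=CCBr
Why: Alkylative dearomatisation of an acylphloroglucinol, the reaction type that turns deoxyhumulones into lupulones: in aqueous base the phenoxide oxygens are solvated, so prenyl bromide is attacked by C5, the carbon between the two phenoxide-bearing carbons C4 and C6, first to give 28 and then again at the same carbon to give the gem-diprenyl β-triketone, whose stabilised enolate resists further alkylation, while the non-acidic C2 stays (S).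

Compound list
1 | 2,4,6-trihydroxybenzaldehyde | O=Cc1c(O)cc(O)cc1O | starting material
2 | benzyl bromide | BrCc1ccccc1 | starting material
3 | 4-(benzyloxy)-2,6-dihydroxybenzaldehyde | O=Cc1c(O)cc(OCc2ccccc2)cc1O | intermediate
4 | 2,4-bis(benzyloxy)-6-hydroxybenzaldehyde | O=Cc1c(O)cc(OCc2ccccc2)cc1OCc1ccccc1 | intermediate
5 | 3,5-bis(benzyloxy)-2-(hydroxymethyl)phenol | OCc1c(O)cc(OCc2ccccc2)cc1OCc1ccccc1 | intermediate
6 | sodium p-toluenesulfinate | Cc1ccc(cc1)S(=O)[O-].[Na+] | starting material
7 | 3,5-bis(benzyloxy)-2-(tosylmethyl)phenol | Cc1ccc(cc1)S(=O)(=O)Cc1c(O)cc(OCc2ccccc2)cc1OCc1ccccc1 | intermediate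
8 | quinine or quinidine (alkaloid configuration not encoded in the SMILES here or below) | COc1ccc2nccc(c2c1)C(C1CC2CCN1CC2C=C)O | starting material
9 | iodomethane | CI | starting material
10 | 9-O-methylquinine or 9-O-methylquinidine | COc1ccc2nccc(c2c1)C(C1CC2CCN1CC2C=C)OC | intermediate
11 | methyl bromoacetate | COC(=O)CBr | starting material
12 | 1-(2-methoxy-2-oxoethyl)-9-O-methylquininium or -quinidinium bromide | COc1ccc2nccc(c2c1)C(C1CC2CC[N+]1(CC(=O)OC)CC2C=C)OC.[Br-] | intermediate
13 | 3,5-bis(benzyloxy)-6-methylidenecyclohexa-2,4-dien-1-one (ortho-quinone methide) | C=C1C(=O)C=C(OCc2ccccc2)C=C1OCc1ccccc1 | intermediate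
14 | 9-O-methylquininium or -quinidinium (methoxycarbonyl)methylide | COc1ccc2nccc(c2c1)C(C1CC2CC[N+]1([CH-]C(=O)OC)CC2C=C)OC | intermediate
15 | betaine, 1-[(1R)-2-[2,4-bis(benzyloxy)-6-oxidophenyl]-1-(methoxycarbonyl)ethyl]-9-O-methylquininium or -quinidinium | COc1ccc2nccc(c2c1)C(C1CC2CC[N+]1([C@@H](C(=O)OC)Cc1c([O-])cc(OCc3ccccc3)cc1OCc1ccccc1)CC2C=C)OC | intermediate
16 | methyl (S)-4,6-bis(benzyloxy)-2,3-dihydrobenzofuran-2-carboxylate | C(c1ccccc1)Oc1cc(OCc2ccccc2)cc2O[C@H](C(=O)OC)Cc12 | intermediate
17 | methylmagnesium bromide | C[Mg]Br | starting material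
18 | (S)-1-[4,6-bis(benzyloxy)-2,3-dihydrobenzofuran-2-yl]ethan-1-one | C(c1ccccc1)Oc1cc(OCc2ccccc2)cc2O[C@H](C(C)=O)Cc12 | intermediate
19 | (S)-2-[4,6-bis(benzyloxy)-2,3-dihydrobenzofuran-2-yl]propan-2-ol | C(c1ccccc1)Oc1cc(OCc2ccccc2)cc2O[C@H](C(C)(C)O)Cc12 | intermediate
20 | N-bromosuccinimide | O=C1CCC(=O)N1Br | starting material
21 | (S)-2-[4,6-bis(benzyloxy)-7-bromo-2,3-dihydrobenzofuran-2-yl]propan-2-ol | C(c1ccccc1)Oc1cc(OCc2ccccc2)c(Br)c2O[C@H](C(C)(C)O)Cc12 | intermediate
22 | N-methoxy-N-methylisobutyramide | CC(C)C(=O)N(C)OC | starting material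
23 | C7 aryllithium, lithium alkoxide of 21 after exchange, (S) | C(c1ccccc1)Oc1cc(OCc2ccccc2)c([Li])c2O[C@H](C(C)(C)O[Li])Cc12 | intermediate
24 | lithium N-methoxy-N-methyl hemiaminal adduct at C7, (2S), new carbinol centre undefined | C(c1ccccc1)Oc1cc(OCc2ccccc2)c(C(O[Li])(C(C)C)N(C)OC)c2O[C@H](C(C)(C)O[Li])Cc12 | intermediate
25 | 1-[(2S)-4,6-bis(benzyloxy)-2-(2-hydroxypropan-2-yl)-2,3-dihydrobenzofuran-7-yl]-2-methylpropan-1-one | C(c1ccccc1)Oc1cc(OCc2ccccc2)c(C(=O)C(C)C)c2O[C@H](C(C)(C)O)Cc12 | intermediate
26 | 1-[(2S)-4,6-dihydroxy-2-(2-hydroxypropan-2-yl)-2,3-dihydrobenzofuran-7-yl]-2-methylpropan-1-one | Oc1cc(O)c(C(=O)C(C)C)c2O[C@H](C(C)(C)O)Cc12 | intermediate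
27 | prenyl bromide (1-bromo-3-methylbut-2-ene) | CC(C)=CCBr | starting material
28 | 1-[(2S)-4,6-dihydroxy-2-(2-hydroxypropan-2-yl)-5-(3-methylbut-2-enyl)-2,3-dihydrobenzofuran-7-yl]-2-methylpropan-1-one | Oc1c(CC=C(C)C)c(O)c(C(=O)C(C)C)c2O[C@H](C(C)(C)O)Cc12 | intermediate
29 | garcinielliptone HD, (2S)-7-(1-hydroxy-2-methylpropylidene)-2-(2-hydroxypropan-2-yl)-5,5-bis(3-methylbut-2-enyl)-2,3-dihydrobenzofuran-4,6(5H,7H)-dione, enol OH syn to the C6 carbonyl | CC(C)=CCC1(CC=C(C)C)C(=O)C2=C(O[C@H](C(C)(C)O)C2)/C(=C(/O)C(C)C)C1=O | target

Total steps: 11. Longest linear sequence: 9 (steps 1, 2, 3, 6, 7, 8, 9, 10, 11); steps 4 and 5 form the side branch to salt 12.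

Steps most likely to fail

Step 6.
- Risks: facial discrimination at the ylide carbon may be poor. Base may epimerise the α-aryloxy ester after ring closure. The methide may self-condense, or the betaine may lose the amine by β-elimination instead of cyclising.
- Fallback with known chemistry, setting out from 7 and 11: dimethyl sulfide is alkylated with 11 to give (2-methoxy-2-oxoethyl)dimethylsulfonium bromide F1. Cs2CO3 in CH2Cl2 converts it into dimethylsulfonium (methoxycarbonyl)methylide F2.
- F2 undergoes the established racemic sulfonium-ylide [4+1] annulation with methide 13 released from 7, giving racemic methyl 4,6-bis(benzyloxy)-2,3-dihydrobenzofuran-2-carboxylate F3.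
- Preparative chromatography on a cellulose tris(3,5-dimethylphenylcarbamate) phase separates 16 from methyl (R)-4,6-bis(benzyloxy)-2,3-dihydrobenzofuran-2-carboxylate F4. F4 is racemised with DBU and recycled.
- The same two bonds and the same ring are formed, the stereochemistry comes from separation, and the route is rejoined at 16.

Step 11.
- Risks: O-alkylation may compete, the reaction may stall after the first alkylation, or the second prenyl group may attack the ring-fusion carbon C3a.
- Fallback, setting out from 26: Tsuji–Trost prenylation with commercial prenyl acetate, the zerovalent palladium catalyst Pd(PPh3)4 and K2CO3 in THF at 50 °C.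
- The electrophile is then a π-prenyl palladium complex that a soft carbon nucleophile attacks at its CH2 terminus. O-allylation is reversible under palladium catalysis, so material should funnel through 28 to the C5,C5-dialkylated product.
- The route is rejoined at 29 and no compound outside the list is made (F0).

Step 9.
- Risks: acyl transfer to a doubly ortho-substituted aryllithium may be slow. Proton transfer from the benzylic CH2 groups or base-induced breakdown of the N-methoxy amide could then win, leading to net protodebromination.
- Fallback, setting out from 21: the same exchange gives 23, which is added to the small and highly electrophilic isobutyraldehyde at −78 °C. This gives 1-[(2S)-4,6-bis(benzyloxy)-2-(2-hydroxypropan-2-yl)-2,3-dihydrobenzofuran-7-yl]-2-methylpropan-1-ol F5 as a mixture of carbinol epimers.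
- Dess–Martin periodinane in CH2Cl2 oxidises the secondary benzylic alcohol and leaves the tertiary one untouched. The route is rejoined at 25.

Further compounds
F1 | step 6 | (2-methoxy-2-oxoethyl)dimethylsulfonium bromide | C[S+](C)CC(=O)OC.[Br-]
F2 | step 6 | dimethylsulfonium (methoxycarbonyl)methylide | C[S+](C)[CH-]C(=O)OC
F3 | step 6 | racemic methyl 4,6-bis(benzyloxy)-2,3-dihydrobenzofuran-2-carboxylate | C(c1ccccc1)Oc1cc(OCc2ccccc2)cc2OC(C(=O)OC)Cc12
F4 | step 6 | methyl (R)-4,6-bis(benzyloxy)-2,3-dihydrobenzofuran-2-carboxylate | C(c1ccccc1)Oc1cc(OCc2ccccc2)cc2O[C@@H](C(=O)OC)Cc12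
F0 | step 11 | none | none
F5 | step 9 | 1-[(2S)-4,6-bis(benzyloxy)-2-(2-hydroxypropan-2-yl)-2,3-dihydrobenzofuran-7-yl]-2-methylpropan-1-ol, both carbinol epimers | C(c1ccccc1)Oc1cc(OCc2ccccc2)c(C(O)C(C)C)c2O[C@H](C(C)(C)O)Cc12
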